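The cyclobutane is disconnected at the C1–C4 ring bond: C1 carries an exocyclic carboxyl carbon and is joined to the catechol-bearing C4, which is what remains when the carbonyl carbon of a cyclopentanone is extruded from the ring. A photochemical Wolff contraction of an all-trans 2,4-diaryl-3-vinyl-5-diazocyclopentanone therefore forms the four-membered ring, the C1–C4 bond and the C1 benzyl ester in one operation, with the C2–C4 stereochemistry carried over. The diazoketone is assembled on (R)-4-silyloxycyclopentenone by two anti conjugate additions and a Suzuki coupling. The vinyl group later becomes the C3 carboxyl, kept distinct from C1 for esterification with protected (R)-danshensu and global hydrogenolysis.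

Key step: step 6

Remark: cyclobutane locants follow the target throughout (C1 carboxyl, C2 4-oxygenated aryl, C3 second carboxyl, C4 3,4-dioxygenated aryl). (R)-Danshensu is taken as the free acid; its sodium salt would only change the base stoichiometry in step 8.

Step 1
Reactants: 1 (R)-4-[(tert-butyldimethylsilyl)oxy]cyclopent-2-en-1-one; 2 1-(benzyloxy)-4-bromobenzene
Product: 5 (R)-4-[4-(benzyloxy)phenyl]cyclopent-2-en-1-one, via 4-(benzyloxy)phenylmagnesium bromide 3 (not isolated), via trans-silyloxy ketone 4 (not isolated)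
Conditions: 2, Mg, THF, reflux; CuBr·SMe2 (20 mol%), then 1, THF, −78 → −40 °C; aq NH4Cl; crude, DBU (1.1 equiv), CH2Cl2, 0 °C
Reagents that add atoms: none
Why: Copper-catalysed conjugate addition of the aryl Grignard reagent should occur at C3 anti to the C4 silyloxy group (substrate control), and E1cB loss of silanol from the β-silyloxy ketone then moves the enone so that the aryl-bearing carbon becomes the (R)-configured γ-centre of the new cyclopentenone.

Step 2
Reactants: 5 (R)-4-[4-(benzyloxy)phenyl]cyclopent-2-en-1-one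
Product: 6 (R)-4-[4-(benzyloxy)phenyl]-2-iodocyclopent-2-en-1-one
Conditions: I2 (1.5 equiv), pyridine/CH2Cl2 (1:1), 0 °C → rt
Reagents that add atoms: iodine, II
Why: Johnson α-iodination of a cyclic enone (pyridine conjugate addition, iodination of the enolate, elimination) runs in a weakly basic medium that should leave the C4 centre untouched.

Step 3
Reactants: 6 (R)-4-[4-(benzyloxy)phenyl]-2-iodocyclopent-2-en-1-one; 7 3,4-bis(benzyloxy)phenylboronic acid
Product: 8 (R)-2-[3,4-bis(benzyloxy)phenyl]-4-[4-(benzyloxy)phenyl]cyclopent-2-en-1-one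
Conditions: Pd(PhCN)2Cl2 (5 mol%), Ph3As (10 mol%), Ag2O (1.5 equiv), THF/H2O (8:1), rt
Reagents that add atoms: none
Why: Suzuki–Miyaura coupling of a 2-iodoenone under silver-oxide promotion proceeds at room temperature without carbonate base, so the benzylic γ-centre is not exposed to heat or strong base.

Step 4
Reactants: 8 (R)-2-[3,4-bis(benzyloxy)phenyl]-4-[4-(benzyloxy)phenyl]cyclopent-2-en-1-one; 9 vinylmagnesium bromide
Product: 11 (2S,3S,4R)-2-[3,4-bis(benzyloxy)phenyl]-4-[4-(benzyloxy)phenyl]-3-ethenylcyclopentan-1-one, via 2,3-cis ketone 10 (not isolated)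
Conditions: 9 (2 equiv), CuBr·SMe2 (20 mol%), THF, −78 → −30 °C; aq NH4Cl; crude, DBU (0.2 equiv), CH2Cl2, rt
Reagents that add atoms: none
Why: Copper-catalysed conjugate addition should deliver the vinyl group to C3 anti to the C4 aryl group, and base equilibration of the acidic α-aryl C2 centre converts any kinetically protonated 2,3-cis ketone into the all-trans isomer, which is the thermodynamic one.

Step 5
Reactants: 11 (2S,3S,4R)-2-[3,4-bis(benzyloxy)phenyl]-4-[4-(benzyloxy)phenyl]-3-ethenylcyclopentan-1-one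
Product: 13 (2S,3S,4R)-2-[3,4-bis(benzyloxy)phenyl]-4-[4-(benzyloxy)phenyl]-5-diazo-3-ethenylcyclopentan-1-one, via hydroxymethylene ketone 12 (not isolated)
Conditions: NaH (2.5 equiv), HCO2Et (5 equiv), EtOH (cat.), THF, 0 °C → rt; aq HCl work-up; crude, p-ABSA (1.2 equiv), Et3N (2 equiv), MeCN, 0 °C → rt
Reagents that add atoms: 4-acetamidobenzenesulfonyl azide (p-ABSA), CC(=O)Nc1ccc(cc1)S(=O)(=O)N=[N+]=[N-]; ethyl formate, CCOC=O (supplies the formyl carbon of 12 only, which leaves again in the transfer)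
Why: Reversible Claisen formylation should end at the C5 methylene, the only α-position able to form a stabilised β-dicarbonyl enolate, and Regitz deformylative diazo transfer then exchanges the formyl group for the diazo group while C2 stays in its thermodynamic trans configuration.

Step 6
Reactants: 13 (2S,3S,4R)-2-[3,4-bis(benzyloxy)phenyl]-4-[4-(benzyloxy)phenyl]-5-diazo-3-ethenylcyclopentan-1-one; 14 benzyl alcohol
Product: 17 benzyl (1R,2S,3S,4R)-4-[3,4-bis(benzyloxy)phenyl]-2-[4-(benzyloxy)phenyl]-3-ethenylcyclobutane-1-carboxylate, via cyclobutylidene ketene 15 (not isolated), via C1-epimeric benzyl ester 16 (not isolated)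
Conditions: hν (365 nm), 14 (10 equiv), THF, rt; then t-BuOK (0.3 equiv), 50 °C
Reagents that add atoms: none
Why: Excitation of the diazoketone expels N2 while the benzylic carbon attached to the carbonyl (C2 of the cyclopentanone, C4 of the product) shifts to the diazo carbon, giving a ketene whose carbon is the former ring carbonyl and which benzyl alcohol captures as the ester. The closest known reaction type is the photochemical Wolff ring contraction of 2-diazocyclopentanones to cyclobutanecarboxylic acid derivatives. The four-membered ring is closed not by a cyclisation but by this 1,2-shift, in which the C1–C4 bond forms as the bond from C4 to the carbonyl carbon breaks. C4 migrates with retention, C2 and C3 are untouched, and the new C1 centre is set under thermodynamic control: benzyloxide in benzyl alcohol (degenerate transesterification) epimerises the ester α-carbon to the isomer trans to both flanking aryl groups, and doing so while C3 still carries a vinyl group avoids any retro-Michael opening of the ring. The step needs rearrangement to outrun 1,2-hydride shift from the adjacent benzylic C–H and O–H insertion, which the enforced s-cis geometry of the cyclic diazoketone and irradiation in its n→π* band, away from the aryl ether chromophores, should secure; regiochemistry is unambiguous because only one carbon besides the diazo carbon is attached to the carbonyl.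

Step 7
Reactants: 17 benzyl (1R,2S,3S,4R)-4-[3,4-bis(benzyloxy)phenyl]-2-[4-(benzyloxy)phenyl]-3-ethenylcyclobutane-1-carboxylate
Product: 19 (1R,2S,3S,4R)-1-[(benzyloxy)carbonyl]-4-[3,4-bis(benzyloxy)phenyl]-2-[4-(benzyloxy)phenyl]cyclobutane-3-carboxylic acid, via C3 aldehyde 18 (not isolated)
Conditions: OsO4 (2 mol%), NaIO4 (4 equiv), 2,6-lutidine (2 equiv), dioxane/H2O (3:1), rt; crude, NaClO2 (3 equiv), NaH2PO4 (3 equiv), 2-methyl-2-butene (10 equiv), t-BuOH/H2O (4:1), rt
Reagents that add atoms: osmium tetroxide, O=[Os](=O)(=O)=O; sodium periodate, [Na+].[O-]I(=O)(=O)=O; sodium chlorite, [Na+].[O-]Cl=O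
Why: Lemieux–Johnson cleavage of the terminal alkene followed by Pinnick oxidation should turn the vinyl group into the C3 carboxylic acid under buffered conditions that spare the benzyl ester, the benzyl ethers and the C3 centre, whose trans relation to both neighbours is the stable one.

Step 8
Reactants: 20 (R)-danshensu [(R)-3-(3,4-dihydroxyphenyl)-2-hydroxypropanoic acid]
Product: 21 benzyl (R)-3-[3,4-bis(benzyloxy)phenyl]-2-hydroxypropanoate
Conditions: BnBr (3.3 equiv), K2CO3 (3.5 equiv), DMF, N2, 0 °C → rt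
Reagents that add atoms: benzyl bromide, BrCc1ccccc1
Why: Carbonate-mediated O-alkylation (Williamson type) should benzylate the carboxylate and both phenols while the much less acidic secondary alcohol stays free and the stereocentre is not involved.

Step 9
Reactants: 19 (1R,2S,3S,4R)-1-[(benzyloxy)carbonyl]-4-[3,4-bis(benzyloxy)phenyl]-2-[4-(benzyloxy)phenyl]cyclobutane-3-carboxylic acid; 21 benzyl (R)-3-[3,4-bis(benzyloxy)phenyl]-2-hydroxypropanoate
Product: 22 benzyl (1R,2R,3S,4S)-3-({[(2R)-1-(benzyloxy)-3-[3,4-bis(benzyloxy)phenyl]-1-oxopropan-2-yl]oxy}carbonyl)-4-[3,4-bis(benzyloxy)phenyl]-2-[4-(benzyloxy)phenyl]cyclobutane-1-carboxylate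
Conditions: DIC (1.5 equiv), DMAP (0.3 equiv), CH2Cl2, 0 °C → rt
Reagents that add atoms: none
Why: Steglich esterification acylates the secondary alcohol without touching its C–O bond, so the carbinol centre is retained, and C3 keeps its stable trans arrangement (the changed descriptors at C2 and C4 reflect CIP priorities only).

Step 10
Reactants: 22 benzyl (1R,2R,3S,4S)-3-({[(2R)-1-(benzyloxy)-3-[3,4-bis(benzyloxy)phenyl]-1-oxopropan-2-yl]oxy}carbonyl)-4-[3,4-bis(benzyloxy)phenyl]-2-[4-(benzyloxy)phenyl]cyclobutane-1-carboxylate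
Product: 23 (1R,2R,3S,4S)-3-{[(1R)-1-carboxy-2-(3,4-dihydroxyphenyl)ethoxy]carbonyl}-4-(3,4-dihydroxyphenyl)-2-(4-hydroxyphenyl)cyclobutane-1-carboxylic acid
Conditions: H2 (1 atm), 10% Pd/C, THF/MeOH (1:1), degassed, rt
Reagents that add atoms: none
Why: Catalytic hydrogenolysis should cleave the two benzyl esters and the five aryl benzyl ethers in one operation while the non-benzylic alkyl ester, the cyclobutane and all stereocentres remain intact.

Compound list
1 | (R)-4-[(tert-butyldimethylsilyl)oxy]cyclopent-2-en-1-one | O=C1C=C[C@H](O[Si](C)(C)C(C)(C)C)C1 | starting material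
2 | 1-(benzyloxy)-4-bromobenzene | Brc1ccc(OCc2ccccc2)cc1 | starting material
3 | 4-(benzyloxy)phenylmagnesium bromide | Br[Mg]c1ccc(OCc2ccccc2)cc1 | intermediate
4 | (3S,4R)-3-[4-(benzyloxy)phenyl]-4-[(tert-butyldimethylsilyl)oxy]cyclopentan-1-one (3,4-trans) | O=C1C[C@@H](c2ccc(OCc3ccccc3)cc2)[C@H](O[Si](C)(C)C(C)(C)C)C1 | intermediate
5 | (R)-4-[4-(benzyloxy)phenyl]cyclopent-2-en-1-one | O=C1C=C[C@H](c2ccc(OCc3ccccc3)cc2)C1 | intermediate
6 | (R)-4-[4-(benzyloxy)phenyl]-2-iodocyclopent-2-en-1-one | O=C1C(I)=C[C@H](c2ccc(OCc3ccccc3)cc2)C1 | intermediate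
7 | 3,4-bis(benzyloxy)phenylboronic acid | OB(O)c1ccc(OCc2ccccc2)c(OCc2ccccc2)c1 | starting material
8 | (R)-2-[3,4-bis(benzyloxy)phenyl]-4-[4-(benzyloxy)phenyl]cyclopent-2-en-1-one | O=C1C(c2ccc(OCc3ccccc3)c(OCc3ccccc3)c2)=C[C@H](c2ccc(OCc3ccccc3)cc2)C1 | intermediate
9 | vinylmagnesium bromide | C=C[Mg]Br | starting material
10 | (2R,3S,4R)-2-[3,4-bis(benzyloxy)phenyl]-4-[4-(benzyloxy)phenyl]-3-ethenylcyclopentan-1-one (2,3-cis-3,4-trans) | O=C1C[C@@H](c2ccc(OCc3ccccc3)cc2)[C@H](C=C)[C@@H]1c1ccc(OCc2ccccc2)c(OCc2ccccc2)c1 | intermediate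
11 | (2S,3S,4R)-2-[3,4-bis(benzyloxy)phenyl]-4-[4-(benzyloxy)phenyl]-3-ethenylcyclopentan-1-one (2,3-trans-3,4-trans) | O=C1C[C@@H](c2ccc(OCc3ccccc3)cc2)[C@H](C=C)[C@H]1c1ccc(OCc2ccccc2)c(OCc2ccccc2)c1 | intermediate
12 | (2S,3S,4R,5Z)-2-[3,4-bis(benzyloxy)phenyl]-4-[4-(benzyloxy)phenyl]-3-ethenyl-5-(hydroxymethylidene)cyclopentan-1-one | O=C1/C(=C\O)[C@@H](c2ccc(OCc3ccccc3)cc2)[C@H](C=C)[C@H]1c1ccc(OCc2ccccc2)c(OCc2ccccc2)c1 | intermediate
13 | (2S,3S,4R)-2-[3,4-bis(benzyloxy)phenyl]-4-[4-(benzyloxy)phenyl]-5-diazo-3-ethenylcyclopentan-1-one (2,3-trans-3,4-trans) | O=C1C(=[N+]=[N-])[C@@H](c2ccc(OCc3ccccc3)cc2)[C@H](C=C)[C@H]1c1ccc(OCc2ccccc2)c(OCc2ccccc2)c1 | intermediate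
14 | benzyl alcohol | OCc1ccccc1 | starting material
15 | {2-[4-(benzyloxy)phenyl]-4-[3,4-bis(benzyloxy)phenyl]-3-ethenylcyclobutylidene}methanone (ketene; ring centres 2,3-trans-3,4-trans as in 17) | O=C=C1[C@@H](c2ccc(OCc3ccccc3)cc2)[C@H](C=C)[C@H]1c1ccc(OCc2ccccc2)c(OCc2ccccc2)c1 | intermediate
16 | benzyl (1S,2S,3S,4R)-4-[3,4-bis(benzyloxy)phenyl]-2-[4-(benzyloxy)phenyl]-3-ethenylcyclobutane-1-carboxylate (C1 epimer of 17, ester cis to both aryl groups) | O=C(OCc1ccccc1)[C@H]1[C@@H](c2ccc(OCc3ccccc3)cc2)[C@H](C=C)[C@H]1c1ccc(OCc2ccccc2)c(OCc2ccccc2)c1 | intermediate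
17 | benzyl (1R,2S,3S,4R)-4-[3,4-bis(benzyloxy)phenyl]-2-[4-(benzyloxy)phenyl]-3-ethenylcyclobutane-1-carboxylate (all-trans) | O=C(OCc1ccccc1)[C@@H]1[C@@H](c2ccc(OCc3ccccc3)cc2)[C@H](C=C)[C@H]1c1ccc(OCc2ccccc2)c(OCc2ccccc2)c1 | intermediate
18 | benzyl (1R,2S,3S,4R)-4-[3,4-bis(benzyloxy)phenyl]-2-[4-(benzyloxy)phenyl]-3-formylcyclobutane-1-carboxylate (all-trans) | O=C(OCc1ccccc1)[C@@H]1[C@@H](c2ccc(OCc3ccccc3)cc2)[C@H](C=O)[C@H]1c1ccc(OCc2ccccc2)c(OCc2ccccc2)c1 | intermediate
19 | (1R,2S,3S,4R)-1-[(benzyloxy)carbonyl]-4-[3,4-bis(benzyloxy)phenyl]-2-[4-(benzyloxy)phenyl]cyclobutane-3-carboxylic acid (all-trans, route locants) | O=C(OCc1ccccc1)[C@@H]1[C@@H](c2ccc(OCc3ccccc3)cc2)[C@H](C(=O)O)[C@H]1c1ccc(OCc2ccccc2)c(OCc2ccccc2)c1 | intermediate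
20 | (R)-danshensu, (R)-3-(3,4-dihydroxyphenyl)-2-hydroxypropanoic acid | O=C(O)[C@H](O)Cc1ccc(O)c(O)c1 | starting material
21 | benzyl (R)-3-[3,4-bis(benzyloxy)phenyl]-2-hydroxypropanoate | O=C(OCc1ccccc1)[C@H](O)Cc1ccc(OCc2ccccc2)c(OCc2ccccc2)c1 | intermediate
22 | benzyl (1R,2R,3S,4S)-3-({[(2R)-1-(benzyloxy)-3-[3,4-bis(benzyloxy)phenyl]-1-oxopropan-2-yl]oxy}carbonyl)-4-[3,4-bis(benzyloxy)phenyl]-2-[4-(benzyloxy)phenyl]cyclobutane-1-carboxylate (all-trans) | O=C(OCc1ccccc1)[C@@H]1[C@@H](c2ccc(OCc3ccccc3)cc2)[C@H](C(=O)O[C@H](Cc2ccc(OCc3ccccc3)c(OCc3ccccc3)c2)C(=O)OCc2ccccc2)[C@H]1c1ccc(OCc2ccccc2)c(OCc2ccccc2)c1 | intermediate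
23 | (1R,2R,3S,4S)-3-{[(1R)-1-carboxy-2-(3,4-dihydroxyphenyl)ethoxy]carbonyl}-4-(3,4-dihydroxyphenyl)-2-(4-hydroxyphenyl)cyclobutane-1-carboxylic acid (CNP0270917.1) | O=C(O)[C@@H]1[C@@H](c2ccc(O)cc2)[C@H](C(=O)O[C@H](Cc2ccc(O)c(O)c2)C(=O)O)[C@H]1c1ccc(O)c(O)c1 | target

Total step count: 10. Longest linear sequence: 9 steps (steps 1–7, 9 and 10, from 1); step 8 is a one-step side branch.

Steps most likely to fail

Step 6. The hindered ketene may be captured too slowly by the bulky alcohol, so that ketene oligomerisation or reaction of the alcohol with the excited diazoketone competes, and equilibration at C1 in the same pot may stall. The fallback separates ring contraction from ester formation. It sets out from 13, which is irradiated (365 nm) in THF/water so that the smallest available nucleophile intercepts the ketene, giving (1S,2S,3S,4R)-4-[3,4-bis(benzyloxy)phenyl]-2-[4-(benzyloxy)phenyl]-3-ethenylcyclobutane-1-carboxylic acid F1 (expected mainly as this C1 epimer; any all-trans acid converges in the same way). O-Alkylation of the carboxylate with benzyl bromide and Cs2CO3 in DMF gives the benzyl esters 16 and 17, and catalytic potassium benzyloxide in benzyl alcohol/THF completes the epimerisation, coming back to the route at 17.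

Step 1 (the same motif is carried through steps 2 and 3). The C4–H of the 4-aryl enone is benzylic and vinylogously acidic, so base may erode the configuration at C4 or move the double bond into conjugation with the aryl ring. The fallback reverses the order of the two conjugate additions so that no 4-aryl enone is ever formed. It sets out from 1: α-iodination (I2, pyridine) gives (R)-4-[(tert-butyldimethylsilyl)oxy]-2-iodocyclopent-2-en-1-one F2. Room-temperature Suzuki coupling with 7 (Pd, Ph3As, Ag2O) gives (R)-2-[3,4-bis(benzyloxy)phenyl]-4-[(tert-butyldimethylsilyl)oxy]cyclopent-2-en-1-one F3. Copper-catalysed addition of 9 anti to the silyloxy group gives (2S,3R,4R)-2-[3,4-bis(benzyloxy)phenyl]-4-[(tert-butyldimethylsilyl)oxy]-3-ethenylcyclopentan-1-one F4, and DBU elimination gives (4S,5S)-5-[3,4-bis(benzyloxy)phenyl]-4-ethenylcyclopent-2-en-1-one F5. Copper-catalysed addition of 3 anti to the C4 vinyl group, followed by the same base equilibration (through 10 if formed), comes back to the route at 11 with the same absolute configuration.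

Step 9. Acyl transfer between a hindered cyclobutane acid and a hindered secondary α-hydroxy ester may be slow, allowing rearrangement of the activated acid to an N-acylurea or base-mediated erosion at the carbinol α-carbon. The fallback makes the ester bond by O-alkylation of the carboxylate instead of acyl activation, using two inversions. It sets out from 21: Appel bromination (CBr4, PPh3, CH2Cl2, 0 °C) with inversion gives benzyl (S)-2-bromo-3-[3,4-bis(benzyloxy)phenyl]propanoate F6. The caesium carboxylate of 19 (Cs2CO3, DMF, rt) then displaces bromide with a second inversion, coming back to the route at 22 with the (R) configuration restored.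

Further compounds
F1 | step 6 | (1S,2S,3S,4R)-4-[3,4-bis(benzyloxy)phenyl]-2-[4-(benzyloxy)phenyl]-3-ethenylcyclobutane-1-carboxylic acid | O=C(O)[C@H]1[C@@H](c2ccc(OCc3ccccc3)cc2)[C@H](C=C)[C@H]1c1ccc(OCc2ccccc2)c(OCc2ccccc2)c1
F2 | step 1 | (R)-4-[(tert-butyldimethylsilyl)oxy]-2-iodocyclopent-2-en-1-one | O=C1C(I)=C[C@H](O[Si](C)(C)C(C)(C)C)C1
F3 | step 1 | (R)-2-[3,4-bis(benzyloxy)phenyl]-4-[(tert-butyldimethylsilyl)oxy]cyclopent-2-en-1-one | O=C1C(c2ccc(OCc3ccccc3)c(OCc3ccccc3)c2)=C[C@H](O[Si](C)(C)C(C)(C)C)C1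
F4 | step 1 | (2S,3R,4R)-2-[3,4-bis(benzyloxy)phenyl]-4-[(tert-butyldimethylsilyl)oxy]-3-ethenylcyclopentan-1-one | O=C1[C@H](c2ccc(OCc3ccccc3)c(OCc3ccccc3)c2)[C@@H](C=C)[C@H](O[Si](C)(C)C(C)(C)C)C1
F5 | step 1 | (4S,5S)-5-[3,4-bis(benzyloxy)phenyl]-4-ethenylcyclopent-2-en-1-one | O=C1C=C[C@H](C=C)[C@H]1c1ccc(OCc2ccccc2)c(OCc2ccccc2)c1
F6 | step 9 | benzyl (S)-2-bromo-3-[3,4-bis(benzyloxy)phenyl]propanoate | O=C(OCc1ccccc1)[C@@H](Br)Cc1ccc(OCc2ccccc2)c(OCc2ccccc2)c1
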